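Assumption: the target has no stereocentre (it is achiral), so "single enantiomer" needs no stereocontrol; racemic transient intermediates lose their stereocentre before the end.

**Retrosynthetic overview**
- Last step: hydrogenolysis of two benzyl ethers (6-O and 2'-O) of the fully assembled flavone.
- The pyranone C-ring is the only ring built, and it is formed last: I2/DMSO oxidative cyclisation of a 2'-hydroxychalcone (O1–C2 bond and C2=C3).
- Key C–C bond (flavone C2–C3): intermolecular Claisen–Schmidt aldol condensation of 5-benzyloxy-2-hydroxy-3,4,6-trimethoxyacetophenone with 2-benzyloxy-6-methoxybenzaldehyde.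
- A-ring ketone from 3,4,5-trimethoxyphenol: O-methylation, Friedel–Crafts acetylation with chelation-controlled ortho-demethylation, Elbs para-hydroxylation, selective benzylation of the non-chelated OH.
- B-ring aldehyde: benzylation of 2-hydroxy-6-methoxybenzaldehyde; both benzene rings are bought intact.

**Route**

Step 1
Reactants: 1 3,4,5-trimethoxyphenol
Product: 2 1,2,3,5-tetramethoxybenzene
Conditions: MeI (1.5 eq), K2CO3 (2 eq), acetone, reflux, 12 h
Reagents that add atoms: iodomethane, CI
Why: Williamson O-methylation of an unhindered phenoxide with a primary iodide is essentially quantitative.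

Step 2
Reactants: 2 1,2,3,5-tetramethoxybenzene
Product: 4 2-hydroxy-3,4,6-trimethoxyacetophenone, via 2,3,4,6-tetramethoxyacetophenone 3 (not isolated)
Conditions: AcCl (1.2 eq), AlCl3 (2.5 eq), Et2O, 0 °C → rt, 16 h; then ice/2 M HCl
Reagents that add atoms: acetyl chloride, CC(Cl)=O
Why: Friedel–Crafts acylation can only occur at the two equivalent free positions, and AlCl3 chelated to the new carbonyl then cleaves the more crowded ortho methoxy (the one flanked by a second OMe), giving the hydrogen-bonded o-hydroxyketone.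

Step 3
Reactants: 4 2-hydroxy-3,4,6-trimethoxyacetophenone
Product: 6 2,5-dihydroxy-3,4,6-trimethoxyacetophenone, via potassium aryl sulfate ester 5 (not isolated)
Conditions: K2S2O8 (1.1 eq), 10% aq KOH, 0 °C → rt, 24 h; acidify to pH 4, wash with Et2O (recover 4); then conc. HCl, 90 °C, 30 min
Reagents that add atoms: potassium peroxodisulfate, [K+].[K+].[O-]S(=O)(=O)OOS(=O)(=O)[O-]
Why: Elbs persulfate oxidation attacks the phenoxide at its para carbon, the only free ring position, and acid hydrolysis of the aryl sulfate releases the hydroquinone.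

Step 4
Reactants: 6 2,5-dihydroxy-3,4,6-trimethoxyacetophenone
Product: 7 5-benzyloxy-2-hydroxy-3,4,6-trimethoxyacetophenone
Conditions: BnBr (1.05 eq), K2CO3 (1.2 eq), acetone, reflux, N2, 6 h
Reagents that add atoms: benzyl bromide, BrCc1ccccc1
Why: In this Williamson etherification the 2-OH is tied up in a strong hydrogen bond to the ketone and is far less nucleophilic, so one equivalent of halide alkylates the 5-OH selectively.

Step 5
Reactants: 8 2-hydroxy-6-methoxybenzaldehyde
Product: 9 2-benzyloxy-6-methoxybenzaldehyde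
Conditions: BnBr (1.2 eq), K2CO3 (2 eq), DMF, 60 °C, 4 h
Reagents that add atoms: benzyl bromide, BrCc1ccccc1
Why: Williamson benzylation in DMF overcomes the hydrogen bond of the single phenol, and the aldehyde is untouched by carbonate.

Step 6
Reactants: 7 5-benzyloxy-2-hydroxy-3,4,6-trimethoxyacetophenone; 9 2-benzyloxy-6-methoxybenzaldehyde
Product: 11 (E)-1-[5-(benzyloxy)-2-hydroxy-3,4,6-trimethoxyphenyl]-3-[2-(benzyloxy)-6-methoxyphenyl]prop-2-en-1-one, via β-hydroxy ketone aldol adduct 10 (not isolated)
Conditions: 9 (1.2 eq), 50% aq KOH (10 eq), EtOH, rt, 48 h, N2; then ice/dil. HCl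
Reagents that add atoms: none
Why: Claisen–Schmidt crossed aldol condensation, in which the methyl ketone enolate adds to the non-enolisable aldehyde and E1cB loss of water gives the conjugated (E)-chalcone; the racemic aldol stereocentre is destroyed on dehydration.

Step 7
Reactants: 11 (E)-2'-hydroxychalcone from step 6
Product: 13 6-(benzyloxy)-2-[2-(benzyloxy)-6-methoxyphenyl]-5,7,8-trimethoxy-4H-chromen-4-one, via flavanone 12 (not isolated)
Conditions: I2 (10 mol%), DMSO, 120 °C, 3 h; aq Na2S2O3 work-up
Reagents that add atoms: none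
Why: Oxidative cyclisation of a 2'-hydroxychalcone, in which intramolecular oxa-Michael addition of the free 2'-phenol gives the racemic flavanone and the I2/DMSO couple (DMSO as terminal oxidant) dehydrogenates C2–C3 to the flavone, leaving benzyl and methyl ethers intact.

Step 8
Reactants: 13 6-(benzyloxy)-2-[2-(benzyloxy)-6-methoxyphenyl]-5,7,8-trimethoxy-4H-chromen-4-one
Product: 14 6,2'-dihydroxy-5,7,8,6'-tetramethoxyflavone
Conditions: H2 (1 atm), 10% Pd/C, EtOAc–MeOH 1:1, rt, 2–6 h (stop at full debenzylation)
Reagents that add atoms: none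
Why: Catalytic hydrogenolysis cleaves both aryl benzyl ethers under conditions that leave aryl methyl ethers and the chromone C2=C3/C=O untouched.

**Compound list**

1 | 3,4,5-trimethoxyphenol | COc1cc(O)cc(OC)c1OC | starting material
2 | 1,2,3,5-tetramethoxybenzene | COc1cc(OC)c(OC)c(OC)c1 | intermediate
3 | 2,3,4,6-tetramethoxyacetophenone (not isolated) | CC(=O)c1c(OC)cc(OC)c(OC)c1OC | intermediate
4 | 2-hydroxy-3,4,6-trimethoxyacetophenone | CC(=O)c1c(OC)cc(OC)c(OC)c1O | intermediate
5 | potassium 3-acetyl-4-hydroxy-2,5,6-trimethoxyphenyl sulfate (not isolated) | CC(=O)c1c(OC)c(OS(=O)(=O)[O-])c(OC)c(OC)c1O.[K+] | intermediate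
6 | 2,5-dihydroxy-3,4,6-trimethoxyacetophenone | CC(=O)c1c(OC)c(O)c(OC)c(OC)c1O | intermediate
7 | 5-benzyloxy-2-hydroxy-3,4,6-trimethoxyacetophenone | CC(=O)c1c(OC)c(OCc2ccccc2)c(OC)c(OC)c1O | intermediate
8 | 2-hydroxy-6-methoxybenzaldehyde | COc1cccc(O)c1C=O | starting material
9 | 2-benzyloxy-6-methoxybenzaldehyde | COc1cccc(OCc2ccccc2)c1C=O | intermediate
10 | 1-[5-(benzyloxy)-2-hydroxy-3,4,6-trimethoxyphenyl]-3-[2-(benzyloxy)-6-methoxyphenyl]-3-hydroxypropan-1-one (racemic, not isolated) | COc1cccc(OCc2ccccc2)c1C(O)CC(=O)c1c(OC)c(OCc2ccccc2)c(OC)c(OC)c1O | intermediate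
11 | (E)-1-[5-(benzyloxy)-2-hydroxy-3,4,6-trimethoxyphenyl]-3-[2-(benzyloxy)-6-methoxyphenyl]prop-2-en-1-one | COc1cccc(OCc2ccccc2)c1/C=C/C(=O)c1c(OC)c(OCc2ccccc2)c(OC)c(OC)c1O | intermediate
12 | 6-(benzyloxy)-2-[2-(benzyloxy)-6-methoxyphenyl]-5,7,8-trimethoxychroman-4-one (racemic flavanone, not isolated) | COc1cccc(OCc2ccccc2)c1C1CC(=O)c2c(OC)c(OCc3ccccc3)c(OC)c(OC)c2O1 | intermediate
13 | 6-(benzyloxy)-2-[2-(benzyloxy)-6-methoxyphenyl]-5,7,8-trimethoxy-4H-chromen-4-one | COc1cccc(OCc2ccccc2)c1-c1cc(=O)c2c(OC)c(OCc3ccccc3)c(OC)c(OC)c2o1 | intermediate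
14 | 6,2'-dihydroxy-5,7,8,6'-tetramethoxyflavone [6-hydroxy-2-(2-hydroxy-6-methoxyphenyl)-5,7,8-trimethoxy-4H-chromen-4-one] | COc1cccc(O)c1-c1cc(=O)c2c(OC)c(O)c(OC)c(OC)c2o1 | target

**Totals**
Total step count: 8. Longest linear sequence: 7 steps (steps 1, 2, 3, 4, 6, 7, 8 from compound 1); the B-ring branch is step 5.

**Three steps most likely to fail, each with a fallback**

Step 3 (Elbs oxidation). The para site is flanked by two methoxy groups and Elbs reactions commonly stop at 30–45% conversion. The fallback sets out from 4 and comes back at 6. Compound 4 is oxidised with Fremy's salt (potassium nitrosodisulfonate, KH2PO4 buffer, acetone–water, rt; Teuber oxidation of a para-unsubstituted phenol) to 2-acetyl-3,5,6-trimethoxy-1,4-benzoquinone F1. The quinone is then reduced with Na2S2O4 in EtOAc–water to the hydroquinone 6.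

Step 6 (aldol condensation). Both partners are di-ortho-substituted and the ketone is deactivated as its phenoxide, so the condensation may stall. Partial closure to flavanone 12 is harmless, since 12 also goes forward in step 7. The fallback sets out from 7 and 9 and comes back at 13, making the same C–C bond by an intermolecular Claisen-type acylation. Aldehyde 9 is oxidised (NaClO2, NaH2PO4, 2-methyl-2-butene, t-BuOH–water; Pinnick) to 2-(benzyloxy)-6-methoxybenzoic acid F2. This is converted with SOCl2 (cat. DMF, toluene, 60 °C) into 2-(benzyloxy)-6-methoxybenzoyl chloride F3. Ketone 7 is deprotonated with LiHMDS (3.5 eq, THF, −78 °C) and C-acylated with F3 to give 1-[5-(benzyloxy)-2-hydroxy-3,4,6-trimethoxyphenyl]-3-[2-(benzyloxy)-6-methoxyphenyl]propane-1,3-dione F4. Cyclodehydration (cat. p-TsOH, toluene, 80 °C) then gives flavone 13 directly, bypassing steps 6 and 7.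

Step 7 (I2/DMSO oxidative cyclisation). The bulky 2,6-disubstituted aryl slows ring closure, and HI formed at 120 °C can attack the 5-OMe or the benzyl ethers on long heating. The fallback sets out from 11 and comes back at 13. Chalcone 11 is closed with NaOAc in refluxing EtOH to flavanone 12, which is isolated this time. It is then dehydrogenated by hydride abstraction with DDQ (2 eq, dioxane, reflux). No compound outside the list is made on this path (none, F0).

**Further compounds**

F1 | step 3 | 2-acetyl-3,5,6-trimethoxy-1,4-benzoquinone | CC(=O)C1=C(OC)C(=O)C(OC)=C(OC)C1=O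
F2 | step 6 | 2-(benzyloxy)-6-methoxybenzoic acid | COc1cccc(OCc2ccccc2)c1C(=O)O
F3 | step 6 | 2-(benzyloxy)-6-methoxybenzoyl chloride | COc1cccc(OCc2ccccc2)c1C(=O)Cl
F4 | step 6 | 1-[5-(benzyloxy)-2-hydroxy-3,4,6-trimethoxyphenyl]-3-[2-(benzyloxy)-6-methoxyphenyl]propane-1,3-dione | COc1cccc(OCc2ccccc2)c1C(=O)CC(=O)c1c(OC)c(OCc2ccccc2)c(OC)c(OC)c1O
F0 | step 7 | none | none
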